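**Plan**

- Retrosynthetic cuts, in order: O3–S (sulfation of a free 3-hydroxyl), the three O–benzyl bonds, C5–O and C7–O (fluoride displacement), O1–C8a (ring C), C3–C4 (enolate acylation), C3–O (alpha-oxygenation of an acetophenone).
- Forward: ring B enters as 4'-(benzyloxy)acetophenone and ring A as 2,4,6-trifluorobenzoyl chloride. The C2–C3–C4 chain is joined by C-acylation, ring C is closed by intramolecular SNAr, and ring A is oxygenated afterwards.
- Enabling feature: on ring A the oxygens O1 (on C8a), O5 and O7 lie ortho, ortho and para to C4a, the carbon that carries the C4 carbonyl. All three ring-A C–O bonds can therefore replace C–F bonds of one symmetric trifluorobenzoyl unit.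
- Protecting groups: O3 carries a methoxymethyl (MOM) group and every phenol a benzyl group, so O3 alone is freed for sulfation.
- Stereochemistry: the target is achiral with no stereocentre. The only sp3 stereocentre on the way (C2 of diketone 7) is racemic, enolisable and disappears on cyclisation.

Key step: step 4

Remark: the sulfate monoesters 13 and 14 are named and drawn as free acids, as in the target SMILES. Compound 13 is handled as its potassium salt, and the acid form of 14 is released only at the very end on a sulfonic acid resin and kept cold.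

**Route**

Step 1
Reactants: 1 4'-(benzyloxy)acetophenone
Product: 3 1-[4-(benzyloxy)phenyl]-2-hydroxyethan-1-one, via hydroxy dimethyl acetal 2 (not isolated)
Conditions: PhI(OAc)2 (1.1 equiv), KOH (3 equiv), MeOH, 0 → 20 °C; then 2 M aq HCl, THF, 20 °C
Reagents that add atoms: water, O (new carbonyl oxygen of 3); methanol, CO (methoxy groups of intermediate 2 only)
Why: Moriarty alpha-hydroxylation with trivalent iodine: the enolate attacks PhI(OAc)2 at carbon, methoxide adds to the carbonyl and expels iodobenzene internally to give a methoxy epoxide that methanol opens to acetal 2 (the former carbonyl oxygen becomes the hydroxyl), and dilute acid then hydrolyses the electron-rich aryl ketal without touching the benzyl ether.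

Step 2
Reactants: 3 1-[4-(benzyloxy)phenyl]-2-hydroxyethan-1-one
Product: 4 1-[4-(benzyloxy)phenyl]-2-(methoxymethoxy)ethan-1-one
Conditions: MOMCl (1.5 equiv), i-Pr2NEt (2 equiv), CH2Cl2, 0 → 20 °C
Reagents that add atoms: chloromethyl methyl ether (MOMCl), COCCl
Why: Standard MOM ether formation, O-alkylation of the primary alcohol by the highly electrophilic alpha-chloro ether under a hindered amine base that does not enolise the ketone.

Step 3
Reactants: 4 1-[4-(benzyloxy)phenyl]-2-(methoxymethoxy)ethan-1-one; 5 2,4,6-trifluorobenzoyl chloride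
Product: 7 1-[4-(benzyloxy)phenyl]-2-(methoxymethoxy)-3-(2,4,6-trifluorophenyl)propane-1,3-dione, via lithium enolate 6 (not isolated)
Conditions: LiN(SiMe3)2 (2.1 equiv), toluene–THF, −78 °C; then 5 (1.0 equiv), −78 → −20 °C; aq NH4Cl
Reagents that add atoms: none
Why: Claisen-type C-acylation of a preformed, chelated lithium enolate by an aroyl chloride in a weakly polar medium that favours attack through carbon; the second equivalent of base takes up the more acidic diketone, and the low temperature keeps amide and enolate away from the ring fluorines.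

Step 4
Reactants: 7 1-[4-(benzyloxy)phenyl]-2-(methoxymethoxy)-3-(2,4,6-trifluorophenyl)propane-1,3-dione
Product: 8 2-[4-(benzyloxy)phenyl]-5,7-difluoro-3-(methoxymethoxy)-4H-chromen-4-one
Conditions: K2CO3 (2.5 equiv), dry DMF, 20 → 50 °C
Reagents that add atoms: none
Why: K2CO3 turns the 2-alkoxy-1,3-diketone into its delocalised enolate, whose oxygen on the carbon bearing the 4-(benzyloxy)phenyl ring adds to a fluorine-bearing ortho carbon of ring A; the anionic sigma adduct is stabilised by the neighbouring C4 carbonyl (charge on C4a) and inductively by the other two fluorines, and loss of fluoride forms O1–C8a (SNAr, addition–elimination). The closest known reaction type is the base-mediated cyclisation of 1-(2-fluoroaryl)-1,3-diketones to chromones and flavones. Ring C closes as a six-membered ring by attack on an aromatic sp2 carbon, a mode that is favoured whether the ipso double bond is counted as exocyclic (C8a=C8, 6-exo-trig) or endocyclic (C8a=C4a, 6-endo-trig). No stereocentre is created, and the labile C2 centre of 7 becomes sp2. The step needs O-cyclisation at one ortho carbon and no bimolecular attack at the para fluorine: the two ortho fluorines are equivalent by symmetry, the central carbon and the other enolate oxygen could only form four-membered rings, and the intramolecular closure should outrun intermolecular substitution at moderate dilution. The fluorides left at C5 and C7 remain activated by the C4 carbonyl for step 5.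

Step 5
Reactants: 8 2-[4-(benzyloxy)phenyl]-5,7-difluoro-3-(methoxymethoxy)-4H-chromen-4-one; 9 benzyl alcohol
Product: 11 5,7-bis(benzyloxy)-2-[4-(benzyloxy)phenyl]-3-(methoxymethoxy)-4H-chromen-4-one, via 7-benzyloxy-5-fluoro ether 10 (not isolated)
Conditions: 9 (3 equiv), NaH (3 equiv), THF–DMF, 0 °C; then 8, 0 → 60 °C
Reagents that add atoms: none
Why: Two intermolecular SNAr displacements by benzyloxide, expected first at C7 (para to the carbonyl-bearing C4a) and then at C5 (ortho), each sigma adduct placing charge on C4a next to the C4 carbonyl; the first benzyloxy group is meta to the remaining fluoride and so does not sit on a charge-bearing carbon of the second adduct.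

Step 6
Reactants: 11 5,7-bis(benzyloxy)-2-[4-(benzyloxy)phenyl]-3-(methoxymethoxy)-4H-chromen-4-one
Product: 12 5,7-bis(benzyloxy)-2-[4-(benzyloxy)phenyl]-3-hydroxy-4H-chromen-4-one
Conditions: 1.25 M HCl in MeOH, THF, 40 °C
Reagents that add atoms: none
Why: Acid-catalysed acetal exchange (MOM cleavage): the acetal on the enolic O3 ionises readily and methanol traps the methoxymethyl cation, whereas the aryl benzyl ethers require much stronger acid.

Step 7
Reactants: 12 5,7-bis(benzyloxy)-2-[4-(benzyloxy)phenyl]-3-hydroxy-4H-chromen-4-one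
Product: 13 5,7-bis(benzyloxy)-2-[4-(benzyloxy)phenyl]-4-oxo-4H-chromen-3-yl hydrogen sulfate
Conditions: SO3·NMe3 (4 equiv), K2CO3 (6 equiv), DMF, 55 °C; isolated as the potassium salt
Reagents that add atoms: sulfur trioxide–trimethylamine complex, C[N+](C)(C)S(=O)(=O)[O-]
Why: O-sulfation of the only free hydroxyl with a sulfur trioxide–amine complex; carbonate generates the flavonolate, which attacks sulfur and displaces trimethylamine.

Step 8
Reactants: 13 5,7-bis(benzyloxy)-2-[4-(benzyloxy)phenyl]-4-oxo-4H-chromen-3-yl hydrogen sulfate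
Product: 14 kaempferol 3-O-sulfate, 5,7-dihydroxy-2-(4-hydroxyphenyl)-4-oxo-4H-chromen-3-yl hydrogen sulfate
Conditions: H2 (1 atm), 10% Pd/C, MeOH–THF, 20 °C; filter; Dowex 50W (H+ form), MeOH–H2O, 0 °C; lyophilise
Reagents that add atoms: none
Why: Catalytic hydrogenolysis of three aryl benzyl ethers on palladium; the sulfate monoester anion and the tetrasubstituted, conjugated C2=C3 bond should be inert under these neutral conditions.

**Compound list**

1 | 4'-(benzyloxy)acetophenone | CC(=O)c1ccc(OCc2ccccc2)cc1 | starting material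
2 | 2-[4-(benzyloxy)phenyl]-2,2-dimethoxyethan-1-ol | COC(CO)(OC)c1ccc(OCc2ccccc2)cc1 | intermediate (not isolated)
3 | 1-[4-(benzyloxy)phenyl]-2-hydroxyethan-1-one | O=C(CO)c1ccc(OCc2ccccc2)cc1 | intermediate
4 | 1-[4-(benzyloxy)phenyl]-2-(methoxymethoxy)ethan-1-one | COCOCC(=O)c1ccc(OCc2ccccc2)cc1 | intermediate
5 | 2,4,6-trifluorobenzoyl chloride | O=C(Cl)c1c(F)cc(F)cc1F | starting material
6 | lithium (Z)-1-[4-(benzyloxy)phenyl]-2-(methoxymethoxy)ethen-1-olate | [Li+].[O-]/C(=C\OCOC)c1ccc(OCc2ccccc2)cc1 | intermediate (not isolated)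
7 | 1-[4-(benzyloxy)phenyl]-2-(methoxymethoxy)-3-(2,4,6-trifluorophenyl)propane-1,3-dione (racemic at C2, keto–enol mixture) | O=C(c1c(F)cc(F)cc1F)C(OCOC)C(=O)c1ccc(OCc2ccccc2)cc1 | intermediate
8 | 2-[4-(benzyloxy)phenyl]-5,7-difluoro-3-(methoxymethoxy)-4H-chromen-4-one | COCOc1c(-c2ccc(OCc3ccccc3)cc2)oc2cc(F)cc(F)c2c1=O | intermediate
9 | benzyl alcohol | OCc1ccccc1 | starting material
10 | 7-(benzyloxy)-2-[4-(benzyloxy)phenyl]-5-fluoro-3-(methoxymethoxy)-4H-chromen-4-one | COCOc1c(-c2ccc(OCc3ccccc3)cc2)oc2cc(OCc3ccccc3)cc(F)c2c1=O | intermediate (not isolated)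
11 | 5,7-bis(benzyloxy)-2-[4-(benzyloxy)phenyl]-3-(methoxymethoxy)-4H-chromen-4-one | COCOc1c(-c2ccc(OCc3ccccc3)cc2)oc2cc(OCc3ccccc3)cc(OCc3ccccc3)c2c1=O | intermediate
12 | 5,7-bis(benzyloxy)-2-[4-(benzyloxy)phenyl]-3-hydroxy-4H-chromen-4-one | O=c1c(O)c(-c2ccc(OCc3ccccc3)cc2)oc2cc(OCc3ccccc3)cc(OCc3ccccc3)c12 | intermediate
13 | 5,7-bis(benzyloxy)-2-[4-(benzyloxy)phenyl]-4-oxo-4H-chromen-3-yl hydrogen sulfate | O=c1c(OS(=O)(=O)O)c(-c2ccc(OCc3ccccc3)cc2)oc2cc(OCc3ccccc3)cc(OCc3ccccc3)c12 | intermediate
14 | kaempferol 3-O-sulfate | O=c1c(OS(=O)(=O)O)c(-c2ccc(O)cc2)oc2cc(O)cc(O)c12 | target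

**Step count**

Total steps: 8. Longest linear sequence: 8 steps (1 → 14).

**Steps most likely to fail**

Step 3. The enolate may be acylated at oxygen instead of carbon to give an enol ester, the product diketone may quench unreacted enolate by proton transfer, and the amide base may displace ring fluorine. The fallback sets out from 4 and returns at 7. The lithium enolate 6 is added to commercial 2,4,6-trifluorobenzaldehyde (THF, −78 °C), an electrophile that the enolate can only attack through carbon. This should give the aldol adduct 1-[4-(benzyloxy)phenyl]-3-hydroxy-2-(methoxymethoxy)-3-(2,4,6-trifluorophenyl)propan-1-one F1 as a mixture of diastereomers. Dess–Martin periodinane (CH2Cl2, NaHCO3, 20 °C) then oxidises both diastereomers to diketone 7.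

Step 5. The second fluoride displacement may stall once the first benzyloxy group has lowered the electrophilicity of the carbonyl system, or benzyloxide may add at C2, open the pyranone and trigger retro-Claisen cleavage. The fallback sets out from 4 and returns at 11. It places both benzyloxy groups on ring A before ring closure, so that the SNAr at O1–C8a is the only fluoride displacement left.
- Commercial 5-fluororesorcinol is benzylated (BnBr, K2CO3, DMF) to 1,3-bis(benzyloxy)-5-fluorobenzene F2.
- Vilsmeier–Haack formylation (POCl3, DMF, then aq NaOAc) should occur para to one benzyloxy group and ortho to fluorine, giving 2,4-bis(benzyloxy)-6-fluorobenzaldehyde F3.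
- Aldol addition of enolate 6 to this aldehyde gives 3-[2,4-bis(benzyloxy)-6-fluorophenyl]-1-[4-(benzyloxy)phenyl]-3-hydroxy-2-(methoxymethoxy)propan-1-one F4.
- Dess–Martin oxidation gives 1-[2,4-bis(benzyloxy)-6-fluorophenyl]-3-[4-(benzyloxy)phenyl]-2-(methoxymethoxy)propane-1,3-dione F5.
- Cs2CO3 in DMF at 90 °C closes ring C by the same enolate-oxygen SNAr and delivers 11.

Step 7. Sulfation of the hindered, hydrogen-bonded 3-hydroxyl may be slow, and the sulfate monoester may hydrolyse while the salt is isolated and purified. The fallback sets out from 12 and returns at 13. It carries the sulfate in protected, neutral form. 2,2,2-Trichloroethyl chlorosulfate with Et3N and DMAP in THF should give 5,7-bis(benzyloxy)-2-[4-(benzyloxy)phenyl]-4-oxo-4H-chromen-3-yl 2,2,2-trichloroethyl sulfate F6, which can be purified on silica. Zinc dust with HCO2NH4 in MeOH–THF then removes the trichloroethyl group by reductive elimination and releases monoester 13. Its ammonium salt is exchanged for the potassium salt before hydrogenolysis.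

**Further compounds**

F1 | step 3 | 1-[4-(benzyloxy)phenyl]-3-hydroxy-2-(methoxymethoxy)-3-(2,4,6-trifluorophenyl)propan-1-one (diastereomer mixture) | COCOC(C(O)c1c(F)cc(F)cc1F)C(=O)c1ccc(OCc2ccccc2)cc1
F2 | step 5 | 1,3-bis(benzyloxy)-5-fluorobenzene | Fc1cc(OCc2ccccc2)cc(OCc2ccccc2)c1
F3 | step 5 | 2,4-bis(benzyloxy)-6-fluorobenzaldehyde | O=Cc1c(F)cc(OCc2ccccc2)cc1OCc1ccccc1
F4 | step 5 | 3-[2,4-bis(benzyloxy)-6-fluorophenyl]-1-[4-(benzyloxy)phenyl]-3-hydroxy-2-(methoxymethoxy)propan-1-one (diastereomer mixture) | COCOC(C(O)c1c(F)cc(OCc2ccccc2)cc1OCc1ccccc1)C(=O)c1ccc(OCc2ccccc2)cc1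
F5 | step 5 | 1-[2,4-bis(benzyloxy)-6-fluorophenyl]-3-[4-(benzyloxy)phenyl]-2-(methoxymethoxy)propane-1,3-dione | COCOC(C(=O)c1c(F)cc(OCc2ccccc2)cc1OCc1ccccc1)C(=O)c1ccc(OCc2ccccc2)cc1
F6 | step 7 | 5,7-bis(benzyloxy)-2-[4-(benzyloxy)phenyl]-4-oxo-4H-chromen-3-yl 2,2,2-trichloroethyl sulfate | O=c1c(OS(=O)(=O)OCC(Cl)(Cl)Cl)c(-c2ccc(OCc3ccccc3)cc2)oc2cc(OCc3ccccc3)cc(OCc3ccccc3)c12
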